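**Retrosynthetic overview**
1. The C10 isovalerate and the C11 acetate come from late-stage functional-group steps. C11 is installed by Stille coupling of a dienyl triflate made from the C4 ketone of a cyclopenta[c]pyranone. C10 comes from a primary hydroxyl that is acylated last.
2. The cyclopentene is closed by an intramolecular vinylogous aldol (C7–C8) between an exocyclic enone γ-carbon and the C8 ketone. This sets C7 and C8 and creates C5=C6.
3. Key radical step: an acyl radical from TBSOCH2CHO (photo-HAT) adds to C9 of an Achmatowicz pyranone, anti to the anomeric alkoxy group. This forms C8–C9 and the trans C1/C9 relationship.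
4. Ring order: the pyran ring is made first (Achmatowicz oxidation of furfuryl alcohol), then the cyclopentene.

Assumption: the two diastereomeric lactate acetals in step 2 are separable, the (1S) isomer is carried forward, and C1 is re-set anomerically in step 7.

---

**Step 1**
Reactants: 1 furfuryl alcohol
Product: 2 6-hydroxy-2H-pyran-3(6H)-one (racemic, equilibrating lactol)
Conditions: NBS, NaHCO3, NaOAc·3H2O, THF/H2O (4:1), 0 °C
Reagents that add atoms: water, O (NBS is only the oxidant; its Br is not retained)
Why: Achmatowicz oxidative ring expansion of the furfuryl alcohol gives the pyranone lactol, and the freely mutarotating C1 means no stereocentre is fixed here.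

**Step 2**
Reactants: 2 lactol; 3 ethyl (S)-lactate
Product: 4 ethyl (2S)-2-{[(2S)-5-oxo-5,6-dihydro-2H-pyran-2-yl]oxy}propanoate
Conditions: 3 (3 equiv), CSA (10 mol%), 4 Å MS, CH2Cl2, 0 °C. Separate diastereomers on silica and recycle the unwanted one under the same acid.
Reagents that add atoms: none
Why: Acid-catalysed acetalisation of the equilibrating lactol gives two diastereomeric acetals that interconvert through the oxocarbenium ion, so chromatographic separation with recycling acts as a dynamic resolution that fixes C1 (S).

**Step 3**
Reactants: 4 acetal pyranone; 5 2-(tert-butyldimethylsilyloxy)acetaldehyde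
Product: 6 C5-(1-hydroxy-2-TBSO-ethyl) enone (carbinol epimers, mixture)
Conditions: 5 (1.5 equiv), PMe3 (20 mol%), THF, 0 °C to rt
Reagents that add atoms: none
Why: Proposed new method: phosphine adds to C9, the phosphonium enolate adds to the aldehyde at C5, and elimination of PMe3 regenerates the enone. This installs the future C6–C7 unit, following phosphine-catalysed Morita–Baylis–Hillman reactions of cyclic enones. The C6 stereocentre is discarded in step 5.

**Step 4 (key radical step)**
Reactants: 6 MBH adduct; 5 2-(TBSO)acetaldehyde
Product: 7 C9-acylated tetrahydropyranone, with C6 and C5 as unspecified epimer mixtures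
Conditions: 5 (3 equiv), TBADT (2 mol%), MeCN (0.4 M), 390 nm LEDs, 15 °C
Reagents that add atoms: none (the aldehyde is a reactant)
Why: Decatungstate HAT abstracts the aldehyde C–H to give the nucleophilic α-silyloxy acyl radical, which adds in Giese fashion to the enone β-carbon C9 from the face anti to the pseudo-axial C1 alkoxy group. This forms C8–C9 with the C8 and OR groups trans, as in the target, and back-HAT then gives C5–H.

**Step 5**
Reactants: 7
Product: 8 exocyclic enone, with the CH2OTBS group cis to C9
Conditions: MsCl, Et3N, CH2Cl2, 0 °C; then DBU, rt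
Reagents that add atoms: none (the mesylate is transient)
Why: E1cB elimination of the β-mesyloxy ketone gives the conjugated alkylidene (E-enone), and the C5 and C6 stereocentres disappear.

**Step 6**
Reactants: 8
Product: 9 tricyclic-free cyclopenta[c]pyranone with C7-OTBS, C8-OH and C8-CH2OTBS
Conditions: TiCl4 (1.2 equiv), i-Pr2NEt (2.5 equiv), CH2Cl2, −78 to −30 °C
Reagents that add atoms: none (isomerisation)
Why: Proposed new method: soft enolisation of the enone gives an extended Ti dienolate whose γ-carbon (C7, bearing OTBS) attacks the C8 ketone intramolecularly (5-exo), closing the cyclopentene and restoring C5=C6. Ti chelation between the C8 carbonyl oxygen and the C1 oxygens should place the C8–O cis to C1, and the bulky C7-OTBS should adopt the trans relationship to the C8–OTi alkoxide. The closest known reactions are TiCl4/amine vinylogous and intramolecular aldols.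

**Step 7**
Reactants: 9
Product: 10 C1-isovalerate
Conditions: (iVal)2O (1.5 equiv), TMSOTf (10 mol%), CH2Cl2, −40 to −10 °C
Reagents that add atoms: isovaleric anhydride, CC(C)CC(=O)OC(=O)CC(C)C
Why: Proposed new method: TMSOTf ionises the lactate acetal to the pyranyl oxocarbenium ion and isovalerate is captured anti to the C9 substituent, re-setting C1 trans to C8 as in the target. This is acetolysis of a glycoside-type acetal, under conditions chosen to leave the hindered tertiary OH and TBS ethers untouched.

**Step 8**
Reactants: 10
Product: 11 dienyl triflate (O–C3H=C4(OTf)–C5=C6)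
Conditions: KHMDS (2.3 equiv), THF, −78 °C; then PhNTf2, −78 to −20 °C
Reagents that add atoms: N-phenyl-bis(trifluoromethanesulfonimide), O=S(=O)(C(F)(F)F)N(c1ccccc1)S(=O)(=O)C(F)(F)F
Why: Kinetic deprotonation occurs at the α′-methylene C3, the only enolisable ketone position because C5 is sp2. The first equivalent of base is consumed by the C8–OH. O-Triflation gives the cross-conjugated diene and no stereocentre changes.

**Step 9**
Reactants: 11
Product: 12 C4-acetoxymethyl dienyl ether
Conditions: Bu3SnCH2OAc (1.3 equiv), Pd(PPh3)4 (5 mol%), LiCl, THF, 65 °C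
Reagents that add atoms: (acetoxymethyl)tributylstannane, CCCC[Sn](CCCC)(CCCC)COC(C)=O
Why: Stille coupling of the vinyl triflate installs C11–OAc under neutral conditions that tolerate the esters, completing the C3=C4–C5=C6 diene.

**Step 10**
Reactants: 12
Product: 13 triol (C7-OH, C8-OH, C10-OH)
Conditions: TBAF, AcOH (1:1, 3 equiv each), THF, 0 °C to rt
Reagents that add atoms: none
Why: Buffered fluoride removes both TBS ethers without cleaving the acetate or ionising the acid-sensitive acyloxy acetal and dienyl ether, and no stereocentres are touched.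

**Step 11**
Reactants: 13
Product: 14 target
Conditions: isovaleryl chloride (1.05 equiv), pyridine, CH2Cl2, −20 °C
Reagents that add atoms: isovaleryl chloride, CC(C)CC(=O)Cl
Why: Acylation is chemoselective for the least hindered primary C10–OH over the secondary allylic C7–OH and the tertiary C8–OH, giving the target.

---

**Compound list**

1 | furfuryl alcohol | OCc1ccco1 | starting material
2 | 6-hydroxy-2H-pyran-3(6H)-one (racemic lactol) | O=C1COC(O)C=C1 | intermediate
3 | ethyl (S)-lactate | C[C@H](O)C(=O)OCC | starting material
4 | ethyl (2S)-2-{[(2S)-5-oxo-5,6-dihydro-2H-pyran-2-yl]oxy}propanoate | O=C1CO[C@@H](O[C@@H](C)C(=O)OCC)C=C1 | intermediate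
5 | 2-(tert-butyldimethylsilyloxy)acetaldehyde | CC(C)(C)[Si](C)(C)OCC=O | starting material
6 | C5-(1-hydroxy-2-TBSO-ethyl) pyranone (carbinol epimers) | O=C1CO[C@@H](O[C@@H](C)C(=O)OCC)C=C1C(O)CO[Si](C)(C)C(C)(C)C | intermediate
7 | C9-(TBSO-acetyl) tetrahydropyranone (C5 and C6 unspecified) | O=C1CO[C@@H](O[C@@H](C)C(=O)OCC)[C@H](C(=O)CO[Si](C)(C)C(C)(C)C)C1C(O)CO[Si](C)(C)C(C)(C)C | intermediate
8 | exocyclic enone, CH2OTBS cis to C9 | O=C1CO[C@@H](O[C@@H](C)C(=O)OCC)[C@H](C(=O)CO[Si](C)(C)C(C)(C)C)/C1=C\CO[Si](C)(C)C(C)(C)C | intermediate
9 | cyclopenta[c]pyranone, lactate acetal, 7-OTBS, 8-OH, 10-OTBS | O=C1CO[C@@H](O[C@@H](C)C(=O)OCC)[C@H]2C1=C[C@H](O[Si](C)(C)C(C)(C)C)[C@]2(O)CO[Si](C)(C)C(C)(C)C | intermediate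
10 | 1-isovalerate of 9 | O=C1CO[C@@H](OC(=O)CC(C)C)[C@H]2C1=C[C@H](O[Si](C)(C)C(C)(C)C)[C@]2(O)CO[Si](C)(C)C(C)(C)C | intermediate
11 | dienyl triflate | FC(F)(F)S(=O)(=O)OC1=CO[C@@H](OC(=O)CC(C)C)[C@H]2C1=C[C@H](O[Si](C)(C)C(C)(C)C)[C@]2(O)CO[Si](C)(C)C(C)(C)C | intermediate
12 | C11-acetate, bis-TBS | CC(=O)OCC1=CO[C@@H](OC(=O)CC(C)C)[C@H]2C1=C[C@H](O[Si](C)(C)C(C)(C)C)[C@]2(O)CO[Si](C)(C)C(C)(C)C | intermediate
13 | 7,8,10-triol | CC(=O)OCC1=CO[C@@H](OC(=O)CC(C)C)[C@H]2C1=C[C@H](O)[C@]2(O)CO | intermediate
14 | target | CC(=O)OCC1=CO[C@@H](OC(=O)CC(C)C)[C@H]2C1=C[C@H](O)[C@]2(O)COC(=O)CC(C)C | target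

---

**Total step count:** 11
**Longest linear sequence:** 11 steps (furfuryl alcohol → 2 → 4 → 6 → 7 → 8 → 9 → 10 → 11 → 12 → 13 → 14)

**Three steps most likely to fail**
1. **Step 6 (vinylogous aldol).** Enolisation may go to C10 or C3 instead of C7, and the 7,8-trans relationship is not assured.
   - Fallback: use glyoxal dimethyl acetal in step 3 so that a C7 aldehyde can be unmasked, then close C7–C8 by an SmI2 pinacol-type coupling. Correct C7 by MnO2 oxidation followed by hydroxyl-directed anti reduction.
2. **Step 4 (acyl-radical hydroacylation).** The α-silyloxy acyl radical may decarbonylate or HAT may occur at the wrong C–H, and facial selectivity may be low.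
   - Fallback: add a lithiated 2-(silyloxymethyl)-1,3-dithiane (Corey–Seebach) conjugately to the enone, then unmask the ketone with Hg(II) or NCS.
3. **Step 3 (MBH on the pyranone).** The γ-alkoxy enone may instead undergo SN2′ ring-opening or oxa-Michael side reactions.
   - Fallback: prepare the C5-substituted pyranone by Achmatowicz oxidation of a 3-substituted furfuryl alcohol, built by regioselective 3-lithiation of a protected furfuryl alcohol followed by addition to 5.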